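## Retrosynthetic overview

1. Target ⇐ reagent-controlled (CBS) reduction of the all-trans 4-aroyl-3-(hydroxymethyl)-2-aryloxolane (a γ-hydroxy aryl ketone).
2. Hydroxy ketone ⇐ homoconjugate opening of a cyclopropyl aryl ketone at its CH2 (iodide, then water) and epimerisation α to the ketone; the precursor is a 1-aroyl-3-oxabicyclo[3.1.0]hexane.
3. Bicycle ⇐ one gold-catalysed alkyne oxidation/cyclopropanation of a 1,6-enyne ether, steered by the allylic C–O stereocentre.
4. Enyne ⇐ Williamson etherification and Sonogashira coupling of (R)-1-(3,4,5-trimethoxyphenyl)allyl alcohol, propargyl bromide and 4-iodoveratrole; the alcohol ⇐ vinyl Grignard addition and Sharpless kinetic resolution.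
5. Ring order: oxolane and cyclopropane close together in step 5; the cyclopropane is opened in step 6, leaving the single oxolane of the target.

Stereochemical reading of the target SMILES used throughout: oxolane C-5 (aryl) R, C-4 (CH2OH) S, C-3 R, carbinol S; the three ring substituents are all-trans.

## Route

Step 1
Reactants: 1 3,4,5-trimethoxybenzaldehyde; 2 vinylmagnesium bromide
Product: 3 rac-1-(3,4,5-trimethoxyphenyl)prop-2-en-1-ol
Conditions: THF, 0 °C to rt; then aq. NH4Cl
Reagents that add atoms: none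
Why: Grignard 1,2-addition to a non-enolisable aryl aldehyde gives the racemic secondary allylic alcohol, which the next step resolves.

Step 2
Reactants: 3 rac-1-(3,4,5-trimethoxyphenyl)prop-2-en-1-ol
Product: 4 (R)-1-(3,4,5-trimethoxyphenyl)prop-2-en-1-ol
Conditions: Ti(OiPr)4 (10 mol%), D-(−)-DIPT (15 mol%), t-BuOOH (0.6 equiv), 4 Å MS, CH2Cl2, −20 °C, to about 55% conversion
Reagents that add atoms: none
Why: Sharpless kinetic resolution (Katsuki–Sharpless epoxidation of a secondary allylic alcohol): with D-(−)-DIPT the (S)-alcohol is epoxidised much faster, so the (R)-alcohol, the future aryl-bearing oxolane carbon, is recovered in high ee.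

Step 3
Reactants: 4 (R)-1-(3,4,5-trimethoxyphenyl)prop-2-en-1-ol; 5 propargyl bromide
Product: 6 5-[(1R)-1-(prop-2-yn-1-yloxy)prop-2-en-1-yl]-1,2,3-trimethoxybenzene
Conditions: NaH, Bu4NI (cat.), THF/DMF, 0 °C to rt
Reagents that add atoms: none
Why: Williamson ether synthesis on the alkoxide; only the O–H bond reacts, so the stereocentre is retained.

Step 4
Reactants: 6 5-[(1R)-1-(prop-2-yn-1-yloxy)prop-2-en-1-yl]-1,2,3-trimethoxybenzene; 7 4-iodo-1,2-dimethoxybenzene
Product: 8 4-[3-({(1R)-1-(3,4,5-trimethoxyphenyl)prop-2-en-1-yl}oxy)prop-1-yn-1-yl]-1,2-dimethoxybenzene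
Conditions: PdCl2(PPh3)2 (2 mol%), CuI (4 mol%), Et3N, THF, rt
Reagents that add atoms: none
Why: Sonogashira coupling of the terminal alkyne with the aryl iodide at room temperature leaves the vinyl group and the stereocentre untouched.

Step 5
Reactants: 8 4-[3-({(1R)-1-(3,4,5-trimethoxyphenyl)prop-2-en-1-yl}oxy)prop-1-yn-1-yl]-1,2-dimethoxybenzene
Product: 9 [(1R,4R,5R)-4-(3,4,5-trimethoxyphenyl)-3-oxabicyclo[3.1.0]hexan-1-yl](3,4-dimethoxyphenyl)methanone
Conditions: (IPr)AuNTf2 (5 mol%; IPr = 1,3-bis(2,6-diisopropylphenyl)imidazol-2-ylidene), 8-methylquinoline N-oxide (2 equiv, slow addition), ClCH2CH2Cl, rt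
Reagents that add atoms: 8-methylquinoline N-oxide, Cc1cccc2ccc[n+]([O-])c12
Why: Gold-catalysed alkyne oxidation/intramolecular cyclopropanation of a 1,6-enyne: the N-oxide attacks the gold-bound alkyne at the aryl-bearing carbon (benzylic stabilisation, inductive effect of the propargylic oxygen), the resulting catalyst-bound α-oxo carbene next to OCH2 cyclopropanates the tethered vinyl group so that oxolane and cyclopropane close together, and the aryl group on the allylic stereocentre sits anti to the new cyclopropane CH2 (it eclipses the small bridgehead H), which sets C-5 as R and, through the cis fusion, C-1 as R.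

Step 6
Reactants: 9 [(1R,4R,5R)-4-(3,4,5-trimethoxyphenyl)-3-oxabicyclo[3.1.0]hexan-1-yl](3,4-dimethoxyphenyl)methanone
Product: 12 [(3R,4S,5R)-4-(hydroxymethyl)-5-(3,4,5-trimethoxyphenyl)oxolan-3-yl](3,4-dimethoxyphenyl)methanone, via iodo ketone 10 (not isolated), via hydroxy ketone epimer mixture 11 (not isolated)
Conditions: Et2AlI (1.5 equiv), CH2Cl2, −40 to 0 °C; then acetone/H2O, Ag2CO3, rt, dark; then filter, DBU (20 mol%), THF, rt
Reagents that add atoms: water, O
Why: Lewis-acid/iodide homoconjugate (SN2-type) opening of the cyclopropyl ketone at its least hindered CH2 gives the γ-iodo ketone, silver-assisted hydrolysis with carbonyl participation replaces iodine by OH, and DBU equilibrates the centre α to the ketone to the all-trans oxolane, while the CH2OH-bearing carbon keeps the configuration set in step 5.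

Step 7
Reactants: 12 [(3R,4S,5R)-4-(hydroxymethyl)-5-(3,4,5-trimethoxyphenyl)oxolan-3-yl](3,4-dimethoxyphenyl)methanone
Product: 13 (S)-(3,4-dimethoxyphenyl)[(3R,4S,5R)-4-(hydroxymethyl)-5-(3,4,5-trimethoxyphenyl)oxolan-3-yl]methanol
Conditions: (R)-Me-CBS (20 mol%), BH3·SMe2 (2.5 equiv), THF, −20 °C; then aq. NH4Cl
Reagents that add atoms: none
Why: Corey–Bakshi–Shibata reduction: the (R)-oxazaborolidine delivers hydride to the aryl ketone with the aryl group as the large substituent, giving the (S)-carbinol under reagent control.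

## Compound list

1 | 3,4,5-trimethoxybenzaldehyde | COc1cc(C=O)cc(OC)c1OC | starting material
2 | vinylmagnesium bromide | C=C[Mg]Br | starting material
3 | rac-1-(3,4,5-trimethoxyphenyl)prop-2-en-1-ol | C=CC(O)c1cc(OC)c(OC)c(OC)c1 | intermediate
4 | (R)-1-(3,4,5-trimethoxyphenyl)prop-2-en-1-ol | C=C[C@@H](O)c1cc(OC)c(OC)c(OC)c1 | intermediate
5 | propargyl bromide (3-bromoprop-1-yne) | BrCC#C | starting material
6 | 5-[(1R)-1-(prop-2-yn-1-yloxy)prop-2-en-1-yl]-1,2,3-trimethoxybenzene | C=C[C@@H](OCC#C)c1cc(OC)c(OC)c(OC)c1 | intermediate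
7 | 4-iodo-1,2-dimethoxybenzene | COc1ccc(I)cc1OC | starting material
8 | 4-[3-({(1R)-1-(3,4,5-trimethoxyphenyl)prop-2-en-1-yl}oxy)prop-1-yn-1-yl]-1,2-dimethoxybenzene | C=C[C@@H](OCC#Cc1ccc(OC)c(OC)c1)c1cc(OC)c(OC)c(OC)c1 | intermediate
9 | [(1R,4R,5R)-4-(3,4,5-trimethoxyphenyl)-3-oxabicyclo[3.1.0]hexan-1-yl](3,4-dimethoxyphenyl)methanone | COc1ccc(cc1OC)C(=O)[C@@]12CO[C@@H](c3cc(OC)c(OC)c(OC)c3)[C@@H]1C2 | intermediate
10 | [(3RS,4R,5R)-4-(iodomethyl)-5-(3,4,5-trimethoxyphenyl)oxolan-3-yl](3,4-dimethoxyphenyl)methanone (C-3 epimer mixture) | COc1ccc(cc1OC)C(=O)C1CO[C@@H](c2cc(OC)c(OC)c(OC)c2)[C@@H]1CI | intermediate (not isolated)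
11 | [(3RS,4S,5R)-4-(hydroxymethyl)-5-(3,4,5-trimethoxyphenyl)oxolan-3-yl](3,4-dimethoxyphenyl)methanone (C-3 epimer mixture) | COc1ccc(cc1OC)C(=O)C1CO[C@@H](c2cc(OC)c(OC)c(OC)c2)[C@@H]1CO | intermediate (not isolated)
12 | [(3R,4S,5R)-4-(hydroxymethyl)-5-(3,4,5-trimethoxyphenyl)oxolan-3-yl](3,4-dimethoxyphenyl)methanone | COc1ccc(cc1OC)C(=O)[C@H]1CO[C@@H](c2cc(OC)c(OC)c(OC)c2)[C@@H]1CO | intermediate
13 | (S)-(3,4-dimethoxyphenyl)[(3R,4S,5R)-4-(hydroxymethyl)-5-(3,4,5-trimethoxyphenyl)oxolan-3-yl]methanol | COc1ccc([C@@H](O)[C@H]2CO[C@@H](c3cc(OC)c(OC)c(OC)c3)[C@@H]2CO)cc1OC | target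

## Step count and risks

Total steps: 7. Longest linear sequence: 7 (steps 1 to 7; all coupling partners are commercial).

The three steps most likely to fail:

Step 5 (gold oxidation/cyclopropanation). Risks: 1,2-hydride shift of the carbene to a β-alkoxy enone, attack of the carbene on the trimethoxyphenyl ring, a second oxidation to a 1,2-diketone, and incomplete anti selectivity, which could not be corrected later. The fallback sets out from 8 and comes back at 9 through a classical diazo ketone. Hydration of the alkyne with (Ph3P)AuNTf2 in wet dioxane gives the β-alkoxy aryl ketone F1. Its enolate (LiN(SiMe3)2, THF, −78 °C) is acylated with 2,2,2-trifluoroethyl trifluoroacetate to the trifluoroacetyl diketone F2. Methanesulfonyl azide and Et3N in wet MeCN transfer the diazo group with loss of the trifluoroacetyl group to give the diazo ketone F3. Rh2(O2CCPh3)4 in CH2Cl2 then converts F3 into a rhodium carbenoid that cyclopropanates the vinyl group to 9.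

Step 6 (cyclopropane opening). Risks: the ring is activated by one ketone only, and the aluminium Lewis acid may ionise the benzylic ether. The fallback sets out from 9 and comes back at 12 without a stoichiometric Lewis acid or silver. MgI2 (20 mol%) in toluene at 80 °C opens the ring with iodide and lets the magnesium enolate close on oxygen (a Cloke–Wilson-type rearrangement) to the fused bicyclic enol ether F4. PPTS in wet THF hydrolyses the aryl enol ether to the γ-hydroxy ketone, and DBU equilibration gives 12.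

Step 7 (carbinol configuration). Risks: the α-branched ketone and the free primary OH (an alkoxyborane that may deliver hydride internally) can erode reagent control. The fallback sets out from 12 and comes back at 13. TBSCl and imidazole give the silyl ether ketone F5. Asymmetric transfer hydrogenation with RuCl(p-cymene)[(S,S)-TsDPEN] in HCO2H/Et3N gives the (S)-carbinol silyl ether F6. Bu4NF in THF releases 13.

Further compounds

F1 | step 5 | 1-(3,4-dimethoxyphenyl)-3-{[(1R)-1-(3,4,5-trimethoxyphenyl)prop-2-en-1-yl]oxy}propan-1-one | C=C[C@@H](OCCC(=O)c1ccc(OC)c(OC)c1)c1cc(OC)c(OC)c(OC)c1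
F2 | step 5 | 1-(3,4-dimethoxyphenyl)-4,4,4-trifluoro-2-({[(1R)-1-(3,4,5-trimethoxyphenyl)prop-2-en-1-yl]oxy}methyl)butane-1,3-dione | C=C[C@@H](OCC(C(=O)C(F)(F)F)C(=O)c1ccc(OC)c(OC)c1)c1cc(OC)c(OC)c(OC)c1
F3 | step 5 | 2-diazo-1-(3,4-dimethoxyphenyl)-3-{[(1R)-1-(3,4,5-trimethoxyphenyl)prop-2-en-1-yl]oxy}propan-1-one | C=C[C@@H](OCC(=[N+]=[N-])C(=O)c1ccc(OC)c(OC)c1)c1cc(OC)c(OC)c(OC)c1
F4 | step 6 | (3aS,4R)-1-(3,4-dimethoxyphenyl)-4-(3,4,5-trimethoxyphenyl)-3a,4-dihydro-3H,6H-furo[3,4-c]furan | COc1ccc(cc1OC)C1=C2CO[C@@H](c3cc(OC)c(OC)c(OC)c3)[C@@H]2CO1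
F5 | step 7 | [(3R,4S,5R)-4-({[tert-butyl(dimethyl)silyl]oxy}methyl)-5-(3,4,5-trimethoxyphenyl)oxolan-3-yl](3,4-dimethoxyphenyl)methanone | COc1ccc(cc1OC)C(=O)[C@H]1CO[C@@H](c2cc(OC)c(OC)c(OC)c2)[C@@H]1CO[Si](C)(C)C(C)(C)C
F6 | step 7 | (S)-[(3R,4S,5R)-4-({[tert-butyl(dimethyl)silyl]oxy}methyl)-5-(3,4,5-trimethoxyphenyl)oxolan-3-yl](3,4-dimethoxyphenyl)methanol | COc1ccc([C@@H](O)[C@H]2CO[C@@H](c3cc(OC)c(OC)c(OC)c3)[C@@H]2CO[Si](C)(C)C(C)(C)C)cc1OC
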